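**Plan**

1. Retrosynthetic cuts, last made first: the C14=C15 vinyl carbinol (from a 13,14-epoxy-15-sulfonate), O6/O7 (cis-dihydroxylation of C6=C7), C12–C13 (B-alkyl Suzuki), C4–C5 (cation–olefin closure of ring A), C1–C10 (Negishi), C9–C20 and C8–C17 (cuprate addition, enolate methylation), C9–C11 (Stille).
2. Enabling feature (halimane numbering): ring A (C1–C5, C10) carries no stereocentre, and its gem-dimethyl carbon C4 is bonded to C5 of the C5=C10 alkene. The C4–C5 bond is therefore the trace of a tertiary C4 cation adding to a ring-B alkene that then loses H5.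
3. Forward order: ring B is bought as a cyclohexenone and fully decorated first (C7 oxygen, C8 methyl, quaternary C9, homoprenyl on C10). Ring A closes in step 13, the C6=C7 alkene and the C13–C16 chain follow, and oxygenation of C6/C7 and unmasking of the vinyl carbinol come last.
4. Stereochemistry: Noyori transfer hydrogenation sets the C7 carbinol, which steers the cuprate (C8) and, through C8, the methylation at C9. C7 is then spent as a mesylate, osmylation anti to the C8 methyl sets C6 and C7, and Sharpless epoxidation sets C13.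
5. Design choice: the cyclisation substrate carries a C7 mesylate and a saturated, already configured C8 instead of a second ring alkene. Only one ring alkene meets the cation, and the two C9 substituents never have to be told apart by a late reagent.

Key step: step 13

Assumption: (2E)-3-iodobut-2-en-1-ol (23) is taken as a catalogue building block; it is otherwise two known steps from but-2-yn-1-ol (stannylcupration, iododestannylation).

**Route**

Step 1
Reactants: 1 1,4-dioxaspiro[4.5]dec-6-en-8-one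
Product: 2 (8S)-1,4-dioxaspiro[4.5]dec-6-en-8-ol
Conditions: RuCl[(S,S)-TsDPEN](p-cymene) (1 mol %), HCO2Na, Bu4NCl, CH2Cl2/H2O, rt
Reagents that add atoms: none
Why: Noyori asymmetric transfer hydrogenation reduces the enone carbonyl 1,2 and, with the alkene taking the place an aryl group has in the usual model, the (S,S)-catalyst should give the (S)-carbinol, the future C7 control centre.

Step 2
Reactants: 2 (8S)-1,4-dioxaspiro[4.5]dec-6-en-8-ol
Product: 3 tert-butyl{[(8S)-1,4-dioxaspiro[4.5]dec-6-en-8-yl]oxy}dimethylsilane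
Conditions: TBSCl, imidazole, DMF, rt
Reagents that add atoms: tert-butyldimethylsilyl chloride CC(C)(C)[Si](C)(C)Cl
Why: Imidazole-mediated silylation (silyl ether formation) caps the carbinol with the bulky group that later shields one face of the enone.

Step 3
Reactants: 3 tert-butyl{[(8S)-1,4-dioxaspiro[4.5]dec-6-en-8-yl]oxy}dimethylsilane
Product: 4 (4S)-4-[(tert-butyldimethylsilyl)oxy]cyclohex-2-en-1-one
Conditions: PPTS (cat.), acetone/H2O, 50 °C
Reagents that add atoms: water O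
Why: Mild acid-catalysed acetal hydrolysis releases the ketone in conjugation with the existing alkene and leaves the silyl ether and the stereocentre untouched.

Step 4
Reactants: 4 (4S)-4-[(tert-butyldimethylsilyl)oxy]cyclohex-2-en-1-one
Product: 5 (4S)-4-[(tert-butyldimethylsilyl)oxy]-2-iodocyclohex-2-en-1-one
Conditions: I2, pyridine, CH2Cl2, 0 °C → rt
Reagents that add atoms: iodine II
Why: Johnson α-iodination of a cyclic enone (conjugate addition of pyridine, iodination of the enolate, elimination) installs the vinyl iodide needed for cross-coupling at the future C9.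

Step 5
Reactants: 5 (4S)-4-[(tert-butyldimethylsilyl)oxy]-2-iodocyclohex-2-en-1-one
Product: 6 (4S)-4-[(tert-butyldimethylsilyl)oxy]-2-(prop-2-en-1-yl)cyclohex-2-en-1-one
Conditions: allylSnBu3, Pd2(dba)3 (2.5 mol %), AsPh3, CuI, NMP, rt
Reagents that add atoms: allyltributylstannane C=CC[Sn](CCCC)(CCCC)CCCC
Why: Stille cross-coupling of an α-iodoenone under arsine and copper(I) acceleration attaches the allyl group that serves as the masked two-carbon C11–C12 arm.

Step 6
Reactants: 6 (4S)-4-[(tert-butyldimethylsilyl)oxy]-2-(prop-2-en-1-yl)cyclohex-2-en-1-one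
Product: 8 (2R,3S,4S)-4-[(tert-butyldimethylsilyl)oxy]-2,3-dimethyl-2-(prop-2-en-1-yl)cyclohexan-1-one, via lithium enolate 7 (not isolated)
Conditions: Me2CuLi (from MeLi, CuI), Et2O, −78 → −20 °C; then HMPA, MeI, −78 → 0 °C
Reagents that add atoms: lithium dimethylcuprate [Li+].C[Cu-]C; iodomethane CI
Why: Gilman conjugate addition should occur anti to the γ-silyloxy group and set C8, and the regiodefined enolate is then C-methylated (enolate alkylation) anti to the new C8 methyl, which sets the quaternary C9 with its methyl trans and its allyl arm cis to the C8 methyl.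

Step 7
Reactants: 8 (2R,3S,4S)-4-[(tert-butyldimethylsilyl)oxy]-2,3-dimethyl-2-(prop-2-en-1-yl)cyclohexan-1-one
Product: 10 (2R,3S,4S)-4-[(tert-butyldimethylsilyl)oxy]-2-(2-hydroxyethyl)-2,3-dimethylcyclohexan-1-one, via keto aldehyde 9 (not isolated)
Conditions: O3, CH2Cl2/MeOH, −78 °C; Me2S, −78 → 0 °C; then NaBH4, −78 °C
Reagents that add atoms: ozone [O-][O+]=O
Why: Ozonolysis with reductive work-up shortens the allyl group to the C11–C12 aldehyde, and sodium borohydride at −78 °C reduces that aldehyde chemoselectively beside the hindered α-quaternary ketone.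

Step 8
Reactants: 10 (2R,3S,4S)-4-[(tert-butyldimethylsilyl)oxy]-2-(2-hydroxyethyl)-2,3-dimethylcyclohexan-1-one
Product: 11 2-[(1R,2S,3S)-3-[(tert-butyldimethylsilyl)oxy]-1,2-dimethyl-6-oxocyclohexyl]ethyl 2,2-dimethylpropanoate
Conditions: PivCl, pyridine, DMAP (cat.), CH2Cl2, 0 °C → rt
Reagents that add atoms: pivaloyl chloride CC(C)(C)C(Cl)=O
Why: DMAP-catalysed acylation of the primary alcohol gives a pivalate that resists base, organozinc and acid and whose oxygen is too poor a nucleophile to trap a cation later.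

Step 9
Reactants: 11 2-[(1R,2S,3S)-3-[(tert-butyldimethylsilyl)oxy]-1,2-dimethyl-6-oxocyclohexyl]ethyl 2,2-dimethylpropanoate
Product: 13 2-[(1R,5S,6S)-5-[(tert-butyldimethylsilyl)oxy]-1,6-dimethyl-2-{[(trifluoromethyl)sulfonyl]oxy}cyclohex-2-en-1-yl]ethyl 2,2-dimethylpropanoate, via potassium enolate 12 (not isolated)
Conditions: KHMDS, THF, −78 °C; PhNTf2, −78 → 0 °C
Reagents that add atoms: N-phenylbis(trifluoromethanesulfonimide) FC(F)(F)S(=O)(=O)N(c1ccccc1)S(=O)(=O)C(F)(F)F
Why: Enolisation can only occur towards C5 because C9 is quaternary, and O-sulfonylation of the enolate (enol triflate formation) fixes the C10=C5 double bond.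

Step 10
Reactants: 13 2-[(1R,5S,6S)-5-[(tert-butyldimethylsilyl)oxy]-1,6-dimethyl-2-{[(trifluoromethyl)sulfonyl]oxy}cyclohex-2-en-1-yl]ethyl 2,2-dimethylpropanoate; 14 5-bromo-2-methylpent-2-ene
Product: 16 2-[(1R,5S,6S)-5-[(tert-butyldimethylsilyl)oxy]-1,6-dimethyl-2-(4-methylpent-3-en-1-yl)cyclohex-2-en-1-yl]ethyl 2,2-dimethylpropanoate, via alkylzinc bromide 15 (not isolated)
Conditions: 14, Zn dust, I2 (5 mol %), DMA, 70 °C; then 13, Pd(dppf)Cl2 (5 mol %), THF, 50 °C
Reagents that add atoms: none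
Why: Negishi sp2–sp3 cross-coupling of an enol triflate with a primary alkylzinc halide made by direct zinc insertion joins C1 to C10 and tolerates the pivalate and the silyl ether.

Step 11
Reactants: 16 2-[(1R,5S,6S)-5-[(tert-butyldimethylsilyl)oxy]-1,6-dimethyl-2-(4-methylpent-3-en-1-yl)cyclohex-2-en-1-yl]ethyl 2,2-dimethylpropanoate
Product: 17 2-[(1R,5S,6S)-5-hydroxy-1,6-dimethyl-2-(4-methylpent-3-en-1-yl)cyclohex-2-en-1-yl]ethyl 2,2-dimethylpropanoate
Conditions: TBAF, THF, 0 °C → rt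
Reagents that add atoms: none
Why: Fluoride-mediated desilylation frees the C7 hydroxyl while the hindered pivalate and both alkenes stay intact.

Step 12
Reactants: 17 2-[(1R,5S,6S)-5-hydroxy-1,6-dimethyl-2-(4-methylpent-3-en-1-yl)cyclohex-2-en-1-yl]ethyl 2,2-dimethylpropanoate
Product: 18 2-[(1R,5S,6S)-5-[(methanesulfonyl)oxy]-1,6-dimethyl-2-(4-methylpent-3-en-1-yl)cyclohex-2-en-1-yl]ethyl 2,2-dimethylpropanoate
Conditions: MsCl, Et3N, CH2Cl2, 0 °C
Reagents that add atoms: methanesulfonyl chloride CS(Cl)(=O)=O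
Why: Sulfonylation (mesylate formation) turns the C7 oxygen into a group that is inert and non-nucleophilic towards acid and cations yet ready to leave in step 14.

Step 13
Reactants: 18 2-[(1R,5S,6S)-5-[(methanesulfonyl)oxy]-1,6-dimethyl-2-(4-methylpent-3-en-1-yl)cyclohex-2-en-1-yl]ethyl 2,2-dimethylpropanoate
Product: 19 2-[(1R,2S,3S)-3-[(methanesulfonyl)oxy]-1,2,5,5-tetramethyl-1,2,3,4,5,6,7,8-octahydronaphthalen-1-yl]ethyl 2,2-dimethylpropanoate
Conditions: MeSO3H (3 equiv), CH2Cl2, −20 → 0 °C; then sat. NaHCO3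
Reagents that add atoms: none
Why: Methanesulfonic acid protonates the terminal trisubstituted alkene at C3 to give the tertiary C4 cation, C5 of the ring-B alkene attacks it (new C4–C5 bond) to give the tertiary C10 cation, and loss of H5 leaves the tetrasubstituted C5=C10 alkene. The closest known reaction type is the proton-initiated cation–olefin cyclisation that closes gem-dimethylcyclohexene rings in cyclogeranyl and ionone chemistry. Ring A closes in a 6-endo-trig mode, because only that mode places the charge on a tertiary carbon (C10), whereas attack at C10 would give a five-membered ring and a secondary cation. No stereocentre is formed, since C5 ends sp2, and C7, C8 and C9 are not touched. The step needs chemoselective initiation and regioselective proton loss: protonation of the ring alkene gives a C10 cation without a productive partner that simply reverts, C10 is flanked by quaternary C9 and can shed only H5 or H1, and reversible protonation should funnel any 1(10)-alkene to the more substituted 5(10)-alkene. The saturated C9 arm with its pivalate and the C7 mesylate offer neither a nucleophile to trap the cation nor an alkene that would stabilise a rearranged C9 cation.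

Step 14
Reactants: 19 2-[(1R,2S,3S)-3-[(methanesulfonyl)oxy]-1,2,5,5-tetramethyl-1,2,3,4,5,6,7,8-octahydronaphthalen-1-yl]ethyl 2,2-dimethylpropanoate
Product: 20 2-[(1R,2R)-1,2,5,5-tetramethyl-1,2,5,6,7,8-hexahydronaphthalen-1-yl]ethyl 2,2-dimethylpropanoate
Conditions: DBU, toluene, 100 °C
Reagents that add atoms: none
Why: Base-induced E2 elimination has to take the allylic C6 hydrogen anti to the mesylate, because H8 is cis to the leaving group, so the C6=C7 alkene forms in conjugation with C5=C10 and C8 is left untouched.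

Step 15
Reactants: 20 2-[(1R,2R)-1,2,5,5-tetramethyl-1,2,5,6,7,8-hexahydronaphthalen-1-yl]ethyl 2,2-dimethylpropanoate
Product: 21 2-[(1R,2R)-1,2,5,5-tetramethyl-1,2,5,6,7,8-hexahydronaphthalen-1-yl]ethan-1-ol
Conditions: DIBAL-H, CH2Cl2, −78 °C; Rochelle salt
Reagents that add atoms: none
Why: DIBAL-H reduction (reductive ester cleavage) removes the pivalate without affecting the diene.

Step 16
Reactants: 21 2-[(1R,2R)-1,2,5,5-tetramethyl-1,2,5,6,7,8-hexahydronaphthalen-1-yl]ethan-1-ol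
Product: 22 (1R,2R)-1-(2-iodoethyl)-1,2,5,5-tetramethyl-1,2,5,6,7,8-hexahydronaphthalene
Conditions: I2, PPh3, imidazole, CH2Cl2, 0 °C → rt
Reagents that add atoms: iodine II
Why: Garegg–Samuelsson (Appel-type) iodination converts the primary alcohol into the iodide with neutral reagents that leave the diene alone.

Step 17
Reactants: 22 (1R,2R)-1-(2-iodoethyl)-1,2,5,5-tetramethyl-1,2,5,6,7,8-hexahydronaphthalene; 23 (2E)-3-iodobut-2-en-1-ol
Product: 26 (2E)-3-methyl-5-[(1R,2R)-1,2,5,5-tetramethyl-1,2,5,6,7,8-hexahydronaphthalen-1-yl]pent-2-en-1-ol, via alkyllithium 24 (not isolated), via borinate complex 25 (not isolated)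
Conditions: t-BuLi (2.1 equiv), Et2O, −78 °C; B-MeO-9-BBN, THF, −78 °C → rt; then 23, Pd(dppf)Cl2 (5 mol %), AsPh3, Cs2CO3, DMF/H2O, rt
Reagents that add atoms: none
Why: Iodine–lithium exchange at −78 °C, capture of the alkyllithium as a B-alkyl-9-BBN borinate and B-alkyl Suzuki–Miyaura coupling with the vinyl iodide form C12–C13 with retention of the E geometry, the low temperature keeping the alkyllithium from adding to the diene.

Step 18
Reactants: 26 (2E)-3-methyl-5-[(1R,2R)-1,2,5,5-tetramethyl-1,2,5,6,7,8-hexahydronaphthalen-1-yl]pent-2-en-1-ol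
Product: 27 [(2S,3S)-3-methyl-3-{2-[(1R,2R)-1,2,5,5-tetramethyl-1,2,5,6,7,8-hexahydronaphthalen-1-yl]ethyl}oxiran-2-yl]methanol
Conditions: Ti(OiPr)4 (10 mol %), L-(+)-DET (12 mol %), t-BuOOH, 4 Å MS, CH2Cl2, −20 °C
Reagents that add atoms: tert-butyl hydroperoxide CC(C)(C)OO
Why: Sharpless asymmetric epoxidation is specific for the allylic alcohol, and with L-(+)-diethyl tartrate the oxygen should be delivered to the face that gives the (13S,14S)-epoxide, as with geraniol, so C13 is set by the reagent.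

Step 19
Reactants: 27 [(2S,3S)-3-methyl-3-{2-[(1R,2R)-1,2,5,5-tetramethyl-1,2,5,6,7,8-hexahydronaphthalen-1-yl]ethyl}oxiran-2-yl]methanol
Product: 28 [(2S,3S)-3-methyl-3-{2-[(1R,2R)-1,2,5,5-tetramethyl-1,2,5,6,7,8-hexahydronaphthalen-1-yl]ethyl}oxiran-2-yl]methyl 4-methylbenzenesulfonate
Conditions: TsCl, Et3N, DMAP (cat.), CH2Cl2, 0 °C
Reagents that add atoms: p-toluenesulfonyl chloride Cc1ccc(cc1)S(Cl)(=O)=O
Why: Sulfonylation of the primary alcohol (tosylate formation) gives a glycidyl-type tosylate that survives oxidation and acylation and is exchanged for iodide at the end.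

Step 20
Reactants: 28 [(2S,3S)-3-methyl-3-{2-[(1R,2R)-1,2,5,5-tetramethyl-1,2,5,6,7,8-hexahydronaphthalen-1-yl]ethyl}oxiran-2-yl]methyl 4-methylbenzenesulfonate
Product: 29 (6S,7R,8S,9R,13S,14S)-13,14-epoxy-6,7-dihydroxyhalim-5(10)-en-15-yl 4-methylbenzenesulfonate
Conditions: OsO4 (5 mol %), NMO, acetone/H2O, 0 °C → rt
Reagents that add atoms: osmium tetroxide O=[Os](=O)(=O)=O; N-methylmorpholine N-oxide C[N+]1([O-])CCOCC1; water O
Why: Upjohn dihydroxylation should occur only at the disubstituted C6=C7 bond, the tetrasubstituted C5=C10 bond being too hindered, and syn addition from the face opposite the allylic C8 methyl and the C9 arm sets C6 and C7 cis to each other and to the C9 methyl.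

Step 21
Reactants: 29 (6S,7R,8S,9R,13S,14S)-13,14-epoxy-6,7-dihydroxyhalim-5(10)-en-15-yl 4-methylbenzenesulfonate
Product: 30 (6S,7R,8S,9R,13S,14S)-7-acetoxy-13,14-epoxy-6-hydroxyhalim-5(10)-en-15-yl 4-methylbenzenesulfonate
Conditions: Ac2O (1.1 equiv), pyridine, CH2Cl2, 0 °C
Reagents that add atoms: acetic anhydride CC(=O)OC(C)=O
Why: Regioselective acylation is expected at the equatorial C7 hydroxyl, because the allylic C6 hydroxyl is pseudo-axial and crowded by the C4 gem-dimethyl group.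

Step 22
Reactants: 30 (6S,7R,8S,9R,13S,14S)-7-acetoxy-13,14-epoxy-6-hydroxyhalim-5(10)-en-15-yl 4-methylbenzenesulfonate
Product: 32 (6S,7R,8S,9R,13S)-6,13-dihydroxyhalima-5(10),14-dien-7-yl acetate, via epoxy iodide 31 (not isolated)
Conditions: NaI, butan-2-one, 60 °C; then Zn dust, EtOH, 60 °C
Reagents that add atoms: none
Why: Finkelstein exchange of the tosylate followed by zinc-mediated reductive β-elimination of the β-iodo epoxide opens the ring towards C14=C15 and releases the tertiary C13 alcohol with its C13–O bond, and hence the S configuration, unchanged, under neutral conditions that spare the acetate.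

**Compound list**

1 | 1,4-dioxaspiro[4.5]dec-6-en-8-one | O=C1CCC2(OCCO2)C=C1 | starting material
2 | (8S)-1,4-dioxaspiro[4.5]dec-6-en-8-ol | O1CCOC12CC[C@H](O)C=C2 | intermediate
3 | tert-butyl{[(8S)-1,4-dioxaspiro[4.5]dec-6-en-8-yl]oxy}dimethylsilane | O1CCOC12CC[C@H](O[Si](C)(C)C(C)(C)C)C=C2 | intermediate
4 | (4S)-4-[(tert-butyldimethylsilyl)oxy]cyclohex-2-en-1-one | O=C1CC[C@H](O[Si](C)(C)C(C)(C)C)C=C1 | intermediate
5 | (4S)-4-[(tert-butyldimethylsilyl)oxy]-2-iodocyclohex-2-en-1-one | O=C1CC[C@H](O[Si](C)(C)C(C)(C)C)C=C1I | intermediate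
6 | (4S)-4-[(tert-butyldimethylsilyl)oxy]-2-(prop-2-en-1-yl)cyclohex-2-en-1-one | O=C1CC[C@H](O[Si](C)(C)C(C)(C)C)C=C1CC=C | intermediate
7 | lithium (3S,4S)-4-[(tert-butyldimethylsilyl)oxy]-3-methyl-2-(prop-2-en-1-yl)cyclohex-1-en-1-olate | [Li+].[O-]C1=C(CC=C)[C@H](C)[C@@H](O[Si](C)(C)C(C)(C)C)CC1 | intermediate
8 | (2R,3S,4S)-4-[(tert-butyldimethylsilyl)oxy]-2,3-dimethyl-2-(prop-2-en-1-yl)cyclohexan-1-one | C=CC[C@@]1(C)C(=O)CC[C@H](O[Si](C)(C)C(C)(C)C)[C@H]1C | intermediate
9 | 2-[(1R,2S,3S)-3-[(tert-butyldimethylsilyl)oxy]-1,2-dimethyl-6-oxocyclohexyl]acetaldehyde | O=CC[C@@]1(C)C(=O)CC[C@H](O[Si](C)(C)C(C)(C)C)[C@H]1C | intermediate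
10 | (2R,3S,4S)-4-[(tert-butyldimethylsilyl)oxy]-2-(2-hydroxyethyl)-2,3-dimethylcyclohexan-1-one | OCC[C@@]1(C)C(=O)CC[C@H](O[Si](C)(C)C(C)(C)C)[C@H]1C | intermediate
11 | 2-[(1R,2S,3S)-3-[(tert-butyldimethylsilyl)oxy]-1,2-dimethyl-6-oxocyclohexyl]ethyl 2,2-dimethylpropanoate | CC(C)(C)C(=O)OCC[C@@]1(C)C(=O)CC[C@H](O[Si](C)(C)C(C)(C)C)[C@H]1C | intermediate
12 | potassium (4S,5S,6R)-4-[(tert-butyldimethylsilyl)oxy]-6-{2-[(2,2-dimethylpropanoyl)oxy]ethyl}-5,6-dimethylcyclohex-1-en-1-olate | [K+].CC(C)(C)C(=O)OCC[C@@]1(C)C([O-])=CC[C@H](O[Si](C)(C)C(C)(C)C)[C@H]1C | intermediate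
13 | 2-[(1R,5S,6S)-5-[(tert-butyldimethylsilyl)oxy]-1,6-dimethyl-2-{[(trifluoromethyl)sulfonyl]oxy}cyclohex-2-en-1-yl]ethyl 2,2-dimethylpropanoate | CC(C)(C)C(=O)OCC[C@@]1(C)C(OS(=O)(=O)C(F)(F)F)=CC[C@H](O[Si](C)(C)C(C)(C)C)[C@H]1C | intermediate
14 | 5-bromo-2-methylpent-2-ene | CC(C)=CCCBr | starting material
15 | bromo(4-methylpent-3-en-1-yl)zinc | CC(C)=CCC[Zn]Br | intermediate
16 | 2-[(1R,5S,6S)-5-[(tert-butyldimethylsilyl)oxy]-1,6-dimethyl-2-(4-methylpent-3-en-1-yl)cyclohex-2-en-1-yl]ethyl 2,2-dimethylpropanoate | CC(C)(C)C(=O)OCC[C@@]1(C)C(CCC=C(C)C)=CC[C@H](O[Si](C)(C)C(C)(C)C)[C@H]1C | intermediate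
17 | 2-[(1R,5S,6S)-5-hydroxy-1,6-dimethyl-2-(4-methylpent-3-en-1-yl)cyclohex-2-en-1-yl]ethyl 2,2-dimethylpropanoate | CC(C)(C)C(=O)OCC[C@@]1(C)C(CCC=C(C)C)=CC[C@H](O)[C@H]1C | intermediate
18 | 2-[(1R,5S,6S)-5-[(methanesulfonyl)oxy]-1,6-dimethyl-2-(4-methylpent-3-en-1-yl)cyclohex-2-en-1-yl]ethyl 2,2-dimethylpropanoate (cyclisation precursor) | CC(C)(C)C(=O)OCC[C@@]1(C)C(CCC=C(C)C)=CC[C@H](OS(C)(=O)=O)[C@H]1C | intermediate
19 | 2-[(1R,2S,3S)-3-[(methanesulfonyl)oxy]-1,2,5,5-tetramethyl-1,2,3,4,5,6,7,8-octahydronaphthalen-1-yl]ethyl 2,2-dimethylpropanoate (cyclisation product) | CC(C)(C)C(=O)OCC[C@@]1(C)C2=C(C[C@H](OS(C)(=O)=O)[C@H]1C)C(C)(C)CCC2 | intermediate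
20 | 2-[(1R,2R)-1,2,5,5-tetramethyl-1,2,5,6,7,8-hexahydronaphthalen-1-yl]ethyl 2,2-dimethylpropanoate | CC(C)(C)C(=O)OCC[C@@]1(C)C2=C(C=C[C@H]1C)C(C)(C)CCC2 | intermediate
21 | 2-[(1R,2R)-1,2,5,5-tetramethyl-1,2,5,6,7,8-hexahydronaphthalen-1-yl]ethan-1-ol | OCC[C@@]1(C)C2=C(C=C[C@H]1C)C(C)(C)CCC2 | intermediate
22 | (1R,2R)-1-(2-iodoethyl)-1,2,5,5-tetramethyl-1,2,5,6,7,8-hexahydronaphthalene | ICC[C@@]1(C)C2=C(C=C[C@H]1C)C(C)(C)CCC2 | intermediate
23 | (2E)-3-iodobut-2-en-1-ol | OC/C=C(\C)I | starting material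
24 | {2-[(1R,2R)-1,2,5,5-tetramethyl-1,2,5,6,7,8-hexahydronaphthalen-1-yl]ethyl}lithium | [Li]CC[C@@]1(C)C2=C(C=C[C@H]1C)C(C)(C)CCC2 | intermediate
25 | lithium 9-methoxy-9-{2-[(1R,2R)-1,2,5,5-tetramethyl-1,2,5,6,7,8-hexahydronaphthalen-1-yl]ethyl}-9-boranuidabicyclo[3.3.1]nonane | [Li+].CO[B-]1(CC[C@@]2(C)C3=C(C=C[C@H]2C)C(C)(C)CCC3)C2CCCC1CCC2 | intermediate
26 | (2E)-3-methyl-5-[(1R,2R)-1,2,5,5-tetramethyl-1,2,5,6,7,8-hexahydronaphthalen-1-yl]pent-2-en-1-ol, i.e. (8R,9R,13E)-halima-5(10),6,13-trien-15-ol | OC/C=C(\C)CC[C@@]1(C)C2=C(C=C[C@H]1C)C(C)(C)CCC2 | intermediate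
27 | [(2S,3S)-3-methyl-3-{2-[(1R,2R)-1,2,5,5-tetramethyl-1,2,5,6,7,8-hexahydronaphthalen-1-yl]ethyl}oxiran-2-yl]methanol, i.e. (8R,9R,13S,14S)-13,14-epoxyhalima-5(10),6-dien-15-ol | OC[C@@H]1O[C@@]1(C)CC[C@@]2(C)C3=C(C=C[C@H]2C)C(C)(C)CCC3 | intermediate
28 | [(2S,3S)-3-methyl-3-{2-[(1R,2R)-1,2,5,5-tetramethyl-1,2,5,6,7,8-hexahydronaphthalen-1-yl]ethyl}oxiran-2-yl]methyl 4-methylbenzenesulfonate | Cc1ccc(cc1)S(=O)(=O)OC[C@@H]1O[C@@]1(C)CC[C@@]2(C)C3=C(C=C[C@H]2C)C(C)(C)CCC3 | intermediate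
29 | (6S,7R,8S,9R,13S,14S)-13,14-epoxy-6,7-dihydroxyhalim-5(10)-en-15-yl 4-methylbenzenesulfonate (6-OH, 7-OH and C9-methyl on one face; C8-methyl and C9 side chain on the other) | Cc1ccc(cc1)S(=O)(=O)OC[C@@H]1O[C@@]1(C)CC[C@@]2(C)C3=C([C@H](O)[C@H](O)[C@H]2C)C(C)(C)CCC3 | intermediate
30 | (6S,7R,8S,9R,13S,14S)-7-acetoxy-13,14-epoxy-6-hydroxyhalim-5(10)-en-15-yl 4-methylbenzenesulfonate | Cc1ccc(cc1)S(=O)(=O)OC[C@@H]1O[C@@]1(C)CC[C@@]2(C)C3=C([C@H](O)[C@H](OC(C)=O)[C@H]2C)C(C)(C)CCC3 | intermediate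
31 | (6S,7R,8S,9R,13S,14R)-13,14-epoxy-6-hydroxy-15-iodohalim-5(10)-en-7-yl acetate | IC[C@@H]1O[C@@]1(C)CC[C@@]2(C)C3=C([C@H](O)[C@H](OC(C)=O)[C@H]2C)C(C)(C)CCC3 | intermediate
32 | (6S,7R,8S,9R,13S)-6,13-dihydroxyhalima-5(10),14-dien-7-yl acetate (CNP0126002.2) | C=C[C@@](C)(O)CC[C@@]1(C)C2=C([C@H](O)[C@H](OC(C)=O)[C@H]1C)C(C)(C)CCC2 | target

**Count**

Total step count: 22. Longest linear sequence: 22 steps (1 → 32).

**Steps most likely to fail**

Step 13 (ring-A closure). What may go wrong: in a poorly basic medium the C10 cation may live long enough for 1,2-shifts from C9, or proton loss may stop at a mixture of 1(10)- and 5(10)-alkenes that does not converge. Fallback: 18 is treated with the mercury(II) triflate–N,N-dimethylaniline complex in nitromethane at −20 °C. The less hindered terminal alkene is activated as a mercurinium ion, C5 closes the same C4–C5 bond, and the amine removes H5 from the C10 cation at once. Brine work-up gives the organomercury chloride 2-[(1R,2S,3S)-6-(chloromercurio)-3-[(methanesulfonyl)oxy]-1,2,5,5-tetramethyl-1,2,3,4,5,6,7,8-octahydronaphthalen-1-yl]ethyl 2,2-dimethylpropanoate F3 (configuration at the mercury-bearing carbon of no consequence). Sodium borohydride in aqueous sodium hydroxide then replaces mercury by hydrogen and the route is rejoined at 19.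

Step 6 (C8 and C9). What may go wrong: poor facial selectivity in the methylation, because the incoming electrophile, although anti to the C8 methyl, is 1,3-syn to the C7 silyloxy group. Fallback: 5 is methylated by Suzuki coupling with trimethylboroxine (Pd(dppf)Cl2, K2CO3, dioxane) to (4S)-4-[(tert-butyldimethylsilyl)oxy]-2-methylcyclohex-2-en-1-one F1. Gilman addition as before and capture of the enolate with allyl chloroformate give allyl (3S,4S)-4-[(tert-butyldimethylsilyl)oxy]-2,3-dimethylcyclohex-1-en-1-yl carbonate F2. Decarboxylative asymmetric allylic alkylation with Pd2(dba)3 and (S)-t-Bu-PHOX then forms C9 under catalyst control, the ligand being the one that should place the allyl group cis to the C8 methyl, and the route is rejoined at 8.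

Step 21 (mono-acetylation). What may go wrong: loss of regiocontrol through competing acetylation at O6, bis-acetylation, or acetyl migration between the cis hydroxyls. Fallback: the allylic C6 hydroxyl of 29 is oxidised selectively with MnO2 to (7R,8S,9R,13S,14S)-13,14-epoxy-7-hydroxy-6-oxohalim-5(10)-en-15-yl 4-methylbenzenesulfonate F4. The one remaining secondary hydroxyl is acetylated (Ac2O, DMAP) to (7R,8S,9R,13S,14S)-7-acetoxy-13,14-epoxy-6-oxohalim-5(10)-en-15-yl 4-methylbenzenesulfonate F5. Luche reduction (NaBH4, CeCl3, MeOH, −78 °C) returns the C6 alcohol, expected pseudo-axial and therefore cis to the acetate because an in-plane C6–O bond would clash with the C4 methyls, and the route is rejoined at 30.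

**Further compounds**

F1 | step 6 | (4S)-4-[(tert-butyldimethylsilyl)oxy]-2-methylcyclohex-2-en-1-one | O=C1CC[C@H](O[Si](C)(C)C(C)(C)C)C=C1C
F2 | step 6 | allyl (3S,4S)-4-[(tert-butyldimethylsilyl)oxy]-2,3-dimethylcyclohex-1-en-1-yl carbonate | C=CCOC(=O)OC1=C(C)[C@H](C)[C@@H](O[Si](C)(C)C(C)(C)C)CC1
F3 | step 13 | 2-[(1R,2S,3S)-6-(chloromercurio)-3-[(methanesulfonyl)oxy]-1,2,5,5-tetramethyl-1,2,3,4,5,6,7,8-octahydronaphthalen-1-yl]ethyl 2,2-dimethylpropanoate | CC(C)(C)C(=O)OCC[C@@]1(C)C2=C(C[C@H](OS(C)(=O)=O)[C@H]1C)C(C)(C)C([Hg]Cl)CC2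
F4 | step 21 | (7R,8S,9R,13S,14S)-13,14-epoxy-7-hydroxy-6-oxohalim-5(10)-en-15-yl 4-methylbenzenesulfonate | Cc1ccc(cc1)S(=O)(=O)OC[C@@H]1O[C@@]1(C)CC[C@@]2(C)C3=C(C(=O)[C@H](O)[C@H]2C)C(C)(C)CCC3
F5 | step 21 | (7R,8S,9R,13S,14S)-7-acetoxy-13,14-epoxy-6-oxohalim-5(10)-en-15-yl 4-methylbenzenesulfonate | Cc1ccc(cc1)S(=O)(=O)OC[C@@H]1O[C@@]1(C)CC[C@@]2(C)C3=C(C(=O)[C@H](OC(C)=O)[C@H]2C)C(C)(C)CCC3
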